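**Assumptions (one line each):**
- Jaspaquinol has no sp3 stereocenter, so it is achiral. The only stereochemistry is the geometry of the two trisubstituted alkenes, with the main chain trans across each. The route sets this in the two HWE steps and preserves it afterwards.
- Dihydro-β-ionone (2) is made from β-ionone (1) instead of being bought.

**Retrosynthesis**
1. Cut the ArCH2–C1 bond. This gives a 2-lithio-1,4-bis(MOM-oxy)benzene and the C20 allylic bromide 12. The hydroquinone is unmasked last.
2. Trace bromide 12 back to alcohol 11, then to dienoate 10 by HWE olefination of the C18 methyl ketone 9. This HWE sets the C2=C3 (E)-alkene.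
3. Make ketone 9 from the C15 allylic bromide 6 by acetoacetate alkylation and decarboxylation.
4. Make bromide 6 from dihydro-β-ionone (2) by HWE, DIBAL-H reduction and bromination. The HWE sets the C6=C7 (E)-alkene. Ketone 2 comes from β-ionone by selective hydrogenation of the enone C=C.
5. No ring is formed. The trimethylcyclohexene ring comes intact from β-ionone and the benzene ring from hydroquinone.

**Route**

**Step 1**
Reactants: 1 (β-ionone)
Product: 2 (dihydro-β-ionone, 4-(2,6,6-trimethylcyclohex-1-en-1-yl)butan-2-one)
Conditions: H2 (1 atm), RhCl(PPh3)3 (2 mol%), toluene, rt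
Reagents that add atoms: none (H2 adds only hydrogen)
Why: Wilkinson's catalyst hydrogenates the unhindered disubstituted enone C=C and leaves the tetrasubstituted ring alkene and the ketone alone. No stereocenter is created. The reaction is a chemoselective homogeneous hydrogenation.

**Step 2**
Reactants: 2 (dihydro-β-ionone), 3 (triethyl phosphonoacetate)
Product: 4 (ethyl (2E)-3-methyl-5-(2,6,6-trimethylcyclohex-1-en-1-yl)pent-2-enoate)
Conditions: NaH, THF, 0 → 50 °C; separate the minor Z isomer by chromatography (E:Z about 3–4:1)
Reagents that add atoms: none beyond reactant 3 (CCOP(=O)(OCC)CC(=O)OCC supplies the =CH–CO2Et unit)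
Why: Horner–Wadsworth–Emmons olefination is thermodynamically controlled and puts the larger chain trans to the ester, which sets the C6=C7 (E)-alkene.

**Step 3**
Reactants: 4
Product: 5 ((2E)-3-methyl-5-(2,6,6-trimethylcyclohex-1-en-1-yl)pent-2-en-1-ol)
Conditions: DIBAL-H (2.2 equiv), CH2Cl2, −78 °C
Reagents that add atoms: none (hydride only)
Why: DIBAL-H reduces the ester 1,2 to the allylic alcohol without touching the alkenes, and the geometry is retained.

**Step 4**
Reactants: 5
Product: 6 ((2E)-1-bromo-3-methyl-5-(2,6,6-trimethylcyclohex-1-en-1-yl)pent-2-ene)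
Conditions: PBr3 (0.4 equiv), Et2O, 0 °C, 30 min; use the crude bromide at once
Reagents that add atoms: phosphorus tribromide, BrP(Br)Br (supplies Br)
Why: This is the standard SN2 conversion of a primary allylic alcohol to its bromide (as for geraniol) and keeps the alkene geometry.

**Step 5**
Reactants: 6, 7 (ethyl acetoacetate)
Product: 8 (ethyl (4E)-2-acetyl-5-methyl-7-(2,6,6-trimethylcyclohex-1-en-1-yl)hept-4-enoate, racemic at the α-carbon)
Conditions: NaOEt (1.1 equiv), EtOH, 0 °C → rt
Reagents that add atoms: none beyond reactant 7 (CCOC(=O)CC(C)=O supplies the acetoacetyl unit)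
Why: Acetoacetate enolate C-alkylation is an SN2 reaction at the primary allylic carbon. The α-stereocenter is racemic and is destroyed in Step 6.

**Step 6**
Reactants: 8
Product: 9 ((5E)-6-methyl-8-(2,6,6-trimethylcyclohex-1-en-1-yl)oct-5-en-2-one)
Conditions: 2 M KOH, EtOH/H2O, 60 °C, 2 h; cool, acidify to pH about 4 with AcOH, 50 °C
Reagents that add atoms: none (CO2 and EtOH are lost)
Why: Saponification followed by decarboxylation of the β-keto acid gives the methyl ketone (ketonic cleavage). The alkenes are untouched.

**Step 7**
Reactants: 9, 3 (triethyl phosphonoacetate)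
Product: 10 (ethyl (2E,6E)-3,7-dimethyl-9-(2,6,6-trimethylcyclohex-1-en-1-yl)nona-2,6-dienoate)
Conditions: NaH, THF, 0 → 50 °C; chromatographic removal of the 2Z isomer
Reagents that add atoms: none beyond reactant 3
Why: The same HWE olefination sets the C2=C3 (E)-alkene. The existing 6E alkene is unaffected.

**Step 8**
Reactants: 10
Product: 11 ((2E,6E)-3,7-dimethyl-9-(2,6,6-trimethylcyclohex-1-en-1-yl)nona-2,6-dien-1-ol)
Conditions: DIBAL-H (2.2 equiv), CH2Cl2, −78 °C
Reagents that add atoms: none
Why: Chemoselective 1,2-reduction of the ester, as in Step 3.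

**Step 9**
Reactants: 11
Product: 12 ((2E,6E)-1-bromo-3,7-dimethyl-9-(2,6,6-trimethylcyclohex-1-en-1-yl)nona-2,6-diene)
Conditions: PBr3 (0.4 equiv), Et2O, 0 °C, 30 min; use the crude bromide at once
Reagents that add atoms: phosphorus tribromide, BrP(Br)Br (supplies Br)
Why: SN2 bromination of the primary allylic alcohol, as in Step 4, with the (E,E)-geometry retained.

**Step 10**
Reactants: 13 (hydroquinone, 1 equiv), 14 (chloromethyl methyl ether, MOMCl, 2.2 equiv; two molecules are incorporated per hydroquinone)
Product: 15 (1,4-bis(methoxymethoxy)benzene)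
Conditions: NaH (2.2 equiv), THF/DMF, 0 °C → rt
Reagents that add atoms: MOMCl, ClCOC, used twice (each molecule supplies one CH2OCH3 group, 2 × C2H5O in total; 2 HCl are lost as NaCl and H2)
Why: Double Williamson-type O-alkylation of the bisphenoxide gives the bis-MOM ether (C6H6O2 + 2 C2H5ClO − 2 HCl = C10H14O4). It makes the phenols inert to organolithiums and gives a directing group for ortho-lithiation. This step is independent of the chain build and can be run in parallel.

**Step 11**
Reactants: 15, 12
Product: 16 (2-[(2E,6E)-3,7-dimethyl-9-(2,6,6-trimethylcyclohex-1-en-1-yl)nona-2,6-dien-1-yl]-1,4-bis(methoxymethoxy)benzene)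
Conditions: n-BuLi (1.1 equiv), THF, 0 °C, 2 h; then CuI (20 mol%), then 12, −78 °C → rt
Reagents that add atoms: none beyond the numbered reactants (n-BuLi and CuI leave no atoms in the product)
Why: MOM-directed ortho-lithiation gives a single aryllithium. Cu-catalysed SN2 alkylation at the primary allylic carbon (not SN2′) keeps both alkene geometries.

**Step 12**
Reactants: 16
Product: 17 (jaspaquinol)
Conditions: 3 M HCl (aq), THF/MeOH 1:2, 40 °C, under Ar and protected from light
Reagents that add atoms: none (the MOM groups are lost as CH2O and MeOH)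
Why: Acid hydrolysis of the aryl MOM acetals is mild enough to leave the trisubstituted alkenes and the tetrasubstituted ring alkene intact.

**Compound list**

| No. | Name | SMILES | Role |
|---|---|---|---|
| 1 | β-ionone | CC(=O)/C=C/C1=C(C)CCCC1(C)C | starting material |
| 2 | dihydro-β-ionone | CC(=O)CCC1=C(C)CCCC1(C)C | intermediate |
| 3 | triethyl phosphonoacetate | CCOP(=O)(OCC)CC(=O)OCC | starting material |
| 4 | ethyl (2E)-3-methyl-5-(2,6,6-trimethylcyclohex-1-en-1-yl)pent-2-enoate | CCOC(=O)/C=C(C)/CCC1=C(C)CCCC1(C)C | intermediate |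
| 5 | (2E)-3-methyl-5-(2,6,6-trimethylcyclohex-1-en-1-yl)pent-2-en-1-ol | OC/C=C(C)/CCC1=C(C)CCCC1(C)C | intermediate |
| 6 | (2E)-1-bromo-3-methyl-5-(2,6,6-trimethylcyclohex-1-en-1-yl)pent-2-ene | BrC/C=C(C)/CCC1=C(C)CCCC1(C)C | intermediate |
| 7 | ethyl acetoacetate | CCOC(=O)CC(C)=O | starting material |
| 8 | ethyl (4E)-2-acetyl-5-methyl-7-(2,6,6-trimethylcyclohex-1-en-1-yl)hept-4-enoate | CCOC(=O)C(C(C)=O)C/C=C(C)/CCC1=C(C)CCCC1(C)C | intermediate |
| 9 | (5E)-6-methyl-8-(2,6,6-trimethylcyclohex-1-en-1-yl)oct-5-en-2-one | CC(=O)CC/C=C(C)/CCC1=C(C)CCCC1(C)C | intermediate |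
| 10 | ethyl (2E,6E)-3,7-dimethyl-9-(2,6,6-trimethylcyclohex-1-en-1-yl)nona-2,6-dienoate | CCOC(=O)/C=C(C)/CC/C=C(C)/CCC1=C(C)CCCC1(C)C | intermediate |
| 11 | (2E,6E)-3,7-dimethyl-9-(2,6,6-trimethylcyclohex-1-en-1-yl)nona-2,6-dien-1-ol | OC/C=C(C)/CC/C=C(C)/CCC1=C(C)CCCC1(C)C | intermediate |
| 12 | (2E,6E)-1-bromo-3,7-dimethyl-9-(2,6,6-trimethylcyclohex-1-en-1-yl)nona-2,6-diene | BrC/C=C(C)/CC/C=C(C)/CCC1=C(C)CCCC1(C)C | intermediate |
| 13 | hydroquinone | Oc1ccc(O)cc1 | starting material |
| 14 | chloromethyl methyl ether (MOMCl) | ClCOC | starting material |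
| 15 | 1,4-bis(methoxymethoxy)benzene | COCOc1ccc(OCOC)cc1 | intermediate |
| 16 | MOM-protected jaspaquinol | COCOc1ccc(OCOC)c(C/C=C(C)/CC/C=C(C)/CCC2=C(C)CCCC2(C)C)c1 | intermediate |
| 17 | jaspaquinol | CC1=C(CC/C(C)=C/CC/C(C)=C/Cc2cc(O)ccc2O)C(C)(C)CCC1 | target |

**Total steps:** 12. **Longest linear sequence:** 11 steps (Steps 1–9, 11, 12, from β-ionone). Step 10 runs in parallel.

**Three steps most likely to fail**
1. **Steps 2 and 7, HWE E/Z control on methyl ketones.** E:Z is only moderate, so yield is lost in separation.
   *Fallback (different approach):* build each trisubstituted alkene by Zr-catalysed carboalumination of a terminal alkyne, which gives complete E-selectivity. Then trap the alkenylalane with ClCO2Et or CO2 to make the unsaturated ester or acid.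
2. **Step 11, aryllithium/allylic bromide coupling.** Bromide 12 is unstable, and SN2′ or Wurtz-type side products can form.
   *Fallback (different approach):* skip the bromide and couple hydroquinone with alcohol 11 by BF3·OEt2-promoted Friedel–Crafts allylation. Alternatively, make an arylzinc from 2-bromo-1,4-dimethoxybenzene and couple it with the allylic carbonate of 11 under Pd catalysis.
3. **Step 12, MOM removal.** Acid can cyclise the hydroquinone onto the alkene to give a chromane, or oxidise it to the quinone.
   *Fallback (different approach):* use the 2,5-dimethoxyaryl series in Step 11, then oxidise with CAN to the quinone and reduce with Na2S2O4 to the hydroquinone. This avoids Brønsted-acid deprotection.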